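**Retrosynthetic overview**
1. Locants (8,9-secokaurane): C10 = CH3-bearing quaternary carbon α to the C9 ketone; C5 = ring-fusion CH next to the C4 gem-dimethyl carbon; C7 = acetoxy carbon; C11 = carbinol carbon; C8=C14–C13–C16–C15(=O) = cyclopentenone.
2. Enabling feature: the cyclohexane (C1–C5, C10) and the ten-membered ring (C5–C6–C7–C8–C14–C13–C12–C11–C9–C10) share only the C5–C10 bond, so both are halves of one 14-membered perimeter. C10 is the α-carbon of the C9 ketone and carries CH3 and CH2, so it is the adduct radical of an isopropenyl ketone. C5 is the far end of the C5=C6–C7(O) allyl unit next to the C4 gem-dimethyl group.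
3. Key disconnection: C5–C10 (transannular 6-exo) plus C1–C2 (14-endo) in one radical chain. This leads back to a monocyclic 2,4-disubstituted cyclopentenone with an ω-iodoalkyl allylic alcohol arm and an α-silyloxy isopropenyl ketone arm.
4. Precursor: C7–C8 by asymmetric Nozaki–Hiyama–Kishi coupling (2-iodoenone + enal); C12–C13 by anti Giese addition to (R)-4-silyloxycyclopentenone followed by β-elimination; C11 from (S)-glycidate.
5. Ring order: cyclopentenone (bought) → transient 14-membered ring → six- and ten-membered rings together. End game: C7 acetate, C16 methylenation, desilylation.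

Key step: step 13

Remark (chemistry): 9 and 11–13 are carried as mixtures of epimers at the C9 carbinol carbon (undefined in their SMILES), which step 10 erases; the CIP label of C13 changes from R to S in step 15 only because C16 gains priority.

**Route**

Step 1
Reactants: 1 3,3-dimethyldihydrofuran-2(3H)-one (α,α-dimethyl-γ-butyrolactone)
Product: 2 ethyl 4-bromo-2,2-dimethylbutanoate
Conditions: HBr (g, sat.), EtOH, 0 °C → rt
Reagents that add atoms: hydrogen bromide (Br); ethanol (CCO)
Why: Acidic lactone opening, in which bromide attacks the unhindered O–CH2 carbon (SN2) and Fischer esterification of the hindered acid blocks relactonisation.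

Step 2
Reactants: 2 ethyl 4-bromo-2,2-dimethylbutanoate
Product: 3 4-bromo-2,2-dimethylbutanal
Conditions: DIBAL-H (1.05 equiv), CH2Cl2, −78 °C; aq Rochelle salt
Reagents that add atoms: none
Why: Partial ester reduction, because the aluminium hemiacetal of the neopentyl-type ester persists at −78 °C so that reduction should stop at the aldehyde and the alkyl bromide is inert.

Step 3
Reactants: 3 4-bromo-2,2-dimethylbutanal
Product: 4 (E)-6-bromo-4,4-dimethylhex-2-enal
Conditions: Ph3P=CHCHO (1.2 equiv), PhMe, 90 °C
Reagents that add atoms: (triphenylphosphoranylidene)acetaldehyde (O=CC=P(c1ccccc1)(c1ccccc1)c1ccccc1)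
Why: Wittig olefination with a stabilised ylide, which should give the (E)-enal (C5=C6) on a non-enolisable aldehyde.

Step 4
Reactants: 5 methyl (S)-oxirane-2-carboxylate (methyl (S)-glycidate)
Product: 6 methyl (R)-2-hydroxy-3-iodopropanoate
Conditions: LiI, AcOH, THF, rt
Reagents that add atoms: lithium iodide ([Li+].[I-])
Why: Regioselective halohydrin formation, in which iodide opens the activated glycidic ester at the CH2 carbon (SN2) so that the C–O bond at the future C11 is untouched and only the CIP label changes.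

Step 5
Reactants: 6 methyl (R)-2-hydroxy-3-iodopropanoate
Product: 7 methyl (R)-2-(tert-butyldimethylsilyloxy)-3-iodopropanoate
Conditions: TBSCl, imidazole, DMF, 0 °C → rt
Reagents that add atoms: tert-butyldimethylsilyl chloride (CC(C)(C)[Si](C)(C)Cl)
Why: Standard O-silylation under a base too weak to trigger β-elimination of iodide.

Step 6
Reactants: 7 methyl (R)-2-(tert-butyldimethylsilyloxy)-3-iodopropanoate
Product: 9 (4R)-4-(tert-butyldimethylsilyloxy)-5-iodo-2-methylpent-1-en-3-ol (C3 epimers), via silyloxy iodo aldehyde 8 (not isolated)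
Conditions: DIBAL-H (1.0 equiv), CH2Cl2, −78 °C; then isopropenylMgBr, THF, −78 → −20 °C; aq NH4Cl/Rochelle salt
Reagents that add atoms: isopropenylmagnesium bromide (C=C(C)[Mg]Br)
Why: One-pot partial reduction and Grignard addition, which avoids isolating the elimination-prone β-iodo aldehyde; the new carbinol centre (C9) need not be controlled because it is oxidised in step 10.

Step 7
Reactants: 9 (4R)-4-(tert-butyldimethylsilyloxy)-5-iodo-2-methylpent-1-en-3-ol; 10 (R)-4-(tert-butyldimethylsilyloxy)cyclopent-2-en-1-one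
Product: 11 (3R,4R)-4-(tert-butyldimethylsilyloxy)-3-[(2S)-2-(tert-butyldimethylsilyloxy)-3-hydroxy-4-methylpent-4-en-1-yl]cyclopentan-1-one
Conditions: 10 (3 equiv), (Me3Si)3SiH (1.2 equiv, slow addition), AIBN (0.1 equiv), PhH (0.5 M in 10), 80 °C
Reagents that add atoms: none
Why: Giese reaction, in which the β-silyloxy primary radical (which does not β-eliminate as the corresponding organometal would) adds to the enone β-carbon anti to the 4-silyloxy group and so sets C13.

Step 8
Reactants: 11 (3R,4R)-4-(tert-butyldimethylsilyloxy)-3-[(2S)-2-(tert-butyldimethylsilyloxy)-3-hydroxy-4-methylpent-4-en-1-yl]cyclopentan-1-one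
Product: 12 (4R)-4-[(2S)-2-(tert-butyldimethylsilyloxy)-3-hydroxy-4-methylpent-4-en-1-yl]cyclopent-2-en-1-one
Conditions: DBU (1.1 equiv), CH2Cl2, 0 °C, short contact
Reagents that add atoms: none
Why: E1cB loss of the β-silyloxy group transposes the enone to C15(=O)–C8=C14 and leaves C13 as the γ-stereocentre, the short cold exposure limiting oxa-Michael addition and γ-epimerisation.

Step 9
Reactants: 12 (4R)-4-[(2S)-2-(tert-butyldimethylsilyloxy)-3-hydroxy-4-methylpent-4-en-1-yl]cyclopent-2-en-1-one
Product: 13 (4R)-2-iodo-4-[(2S)-2-(tert-butyldimethylsilyloxy)-3-hydroxy-4-methylpent-4-en-1-yl]cyclopent-2-en-1-one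
Conditions: I2 (1.5 equiv), pyridine–CH2Cl2 1:1, 0 °C → rt
Reagents that add atoms: iodine (II)
Why: Amine-mediated α-iodination of an enone (addition, iodination, elimination), run while the second enone is still masked as its alcohol so that only C8 can react.

Step 10
Reactants: 13 (4R)-2-iodo-4-[(2S)-2-(tert-butyldimethylsilyloxy)-3-hydroxy-4-methylpent-4-en-1-yl]cyclopent-2-en-1-one
Product: 14 (4R)-2-iodo-4-[(2S)-2-(tert-butyldimethylsilyloxy)-4-methyl-3-oxopent-4-en-1-yl]cyclopent-2-en-1-one
Conditions: Dess–Martin periodinane, CH2Cl2, 0 °C → rt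
Reagents that add atoms: none
Why: Dess–Martin oxidation under non-basic conditions funnels both C9 epimers into the single isopropenyl ketone without touching the α-silyloxy centre C11.

Step 11
Reactants: 14 (4R)-2-iodo-4-[(2S)-2-(tert-butyldimethylsilyloxy)-4-methyl-3-oxopent-4-en-1-yl]cyclopent-2-en-1-one; 4 (E)-6-bromo-4,4-dimethylhex-2-enal
Product: 15 (4R)-2-[(1R,2E)-6-bromo-1-hydroxy-4,4-dimethylhex-2-en-1-yl]-4-[(2S)-2-(tert-butyldimethylsilyloxy)-4-methyl-3-oxopent-4-en-1-yl]cyclopent-2-en-1-one
Conditions: CrCl2 (4 equiv), chiral oxazoline–sulfonamide ligand (4.4 equiv, the antipode that directs attack to the Si face of the aldehyde), Et3N (4.4 equiv), NiCl2·2,9-dimethylphenanthroline (2 mol %), THF, rt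
Reagents that add atoms: none
Why: Asymmetric Nozaki–Hiyama–Kishi coupling, in which the alkenylchromium species adds 1,2 to the aldehyde only (ketones, enones and the alkyl bromide survive) and the ligand sets (7R) by reagent control, any C7 epimer being a separable diastereomer.

Step 12
Reactants: 15 (4R)-2-[(1R,2E)-6-bromo-1-hydroxy-4,4-dimethylhex-2-en-1-yl]-4-[(2S)-2-(tert-butyldimethylsilyloxy)-4-methyl-3-oxopent-4-en-1-yl]cyclopent-2-en-1-one
Product: 16 (4R)-2-[(1R,2E)-1-hydroxy-6-iodo-4,4-dimethylhex-2-en-1-yl]-4-[(2S)-2-(tert-butyldimethylsilyloxy)-4-methyl-3-oxopent-4-en-1-yl]cyclopent-2-en-1-one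
Conditions: NaI (5 equiv), acetone, 50 °C, dark
Reagents that add atoms: sodium iodide ([Na+].[I-])
Why: Finkelstein exchange at the unhindered primary carbon under neutral conditions gives the iodide, whose halogen abstraction outruns silyl radical addition to the enones in the next step.

Step 13
Reactants: 16 (4R)-2-[(1R,2E)-1-hydroxy-6-iodo-4,4-dimethylhex-2-en-1-yl]-4-[(2S)-2-(tert-butyldimethylsilyloxy)-4-methyl-3-oxopent-4-en-1-yl]cyclopent-2-en-1-one
Product: 18 (5R,7R,10R,11S,13R)-11-(tert-butyldimethylsilyloxy)-7-hydroxy-17-nor-8,9-secokaur-8(14)-ene-9,15-dione (6/10/5 tricycle), via 14-membered α-keto radical 17 (not isolated)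
Conditions: (Me3Si)3SiH (1.3 equiv) + AIBN (0.3 equiv) by syringe pump (10 h) into 16 (2 mM), degassed PhH, 80 °C
Reagents that add atoms: none
Why: Iodine abstraction gives the nucleophilic primary C2 radical, which can reach its own alkene only by 4-exo or 5-endo paths and therefore adds to the free CH2 terminus (C1) of the isopropenyl ketone in a 14-endo-trig macrocyclisation; the electrophilic tertiary α-keto radical 17 so formed at C10 attacks C5 across the ring in a 6-exo-trig closure that makes the cyclohexane and, in a formal 10-endo sense, turns the rest of the perimeter into the ten-membered ring, and the secondary C6 radical takes hydrogen from the silane. The closest known reaction types are the endo radical macrocyclisation of ω-iodoalkyl enones and the radical macrocyclisation–transannular cyclisation cascades of iodo polyenones, both run with a group 14 hydride at high dilution. C5 is controlled by C7: in the (E)-allylic alcohol the C7–H bond eclipses the alkene, C8 (the tether to C10) lies on one face and the hydroxyl, held by its hydrogen bond to the C15 carbonyl, on the other, so C10 arrives anti to oxygen, which for (7R) gives (5R). C10 is controlled by the chair-like transition state of the exo closure, in which both macrocycle arms (C6 on C5, C9 on C10) are equatorial and the methyl group is axial and anti to H5, a kaurane-like fold that the C13-anchored cyclopentenone bridge can span. The step needs chemoselectivity among three alkenes, and polarity and geometry secure it: the nucleophilic radical takes the best acceptor, whereas the electrophilic C10 radical avoids the electron-poor C14 (whose attack would also put the conjugated C9 carbonyl inside a six-membered transition state) and takes the only unconjugated alkene, exo closure at C5 being helped by the C4 gem-dimethyl group, which also removes all allylic hydrogens on that side. Slow addition of the poor hydrogen donor (Me3Si)3SiH at high dilution keeps bimolecular reduction and oligomerisation behind the two cyclisations.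

Step 14
Reactants: 18 (5R,7R,10R,11S,13R)-11-(tert-butyldimethylsilyloxy)-7-hydroxy-17-nor-8,9-secokaur-8(14)-ene-9,15-dione
Product: 19 (5R,7R,10R,11S,13R)-7-acetoxy-11-(tert-butyldimethylsilyloxy)-17-nor-8,9-secokaur-8(14)-ene-9,15-dione
Conditions: Ac2O, pyridine, DMAP (cat.), CH2Cl2, 0 °C
Reagents that add atoms: acetic anhydride (CC(=O)OC(C)=O)
Why: O-Acylation of the only free hydroxyl with retention at C7, placed after the radical step so that no β-acyloxy radical at C6 (prone to a 1,2-acyloxy shift) is ever formed.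

Step 15
Reactants: 19 (5R,7R,10R,11S,13R)-7-acetoxy-11-(tert-butyldimethylsilyloxy)-17-nor-8,9-secokaur-8(14)-ene-9,15-dione
Product: 22 (5R,7R,10R,11S,13S)-7-acetoxy-11-(tert-butyldimethylsilyloxy)-8,9-secokaura-8(14),16-diene-9,15-dione, via Mannich base 20 (not isolated), via trimethylammonium iodide 21 (not isolated)
Conditions: LiHMDS (1.05 equiv), THF, −78 °C; Me2N=CH2+ I−, −78 → −20 °C; then MeI, Et2O–CH2Cl2, rt; then sat. aq NaHCO3, CH2Cl2, rt
Reagents that add atoms: Eschenmoser's salt, N,N-dimethylmethyleneiminium iodide (C[N+](C)=C.[I-])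
Why: Kinetic α′-deprotonation of the cyclopentenone at C16 (faster than at the acetate or at the C9 ketone, which is flanked by quaternary C10 and silyloxy-bearing C11), Mannich reaction, quaternisation and mild Hofmann-type elimination install the exocyclic methylene without touching C13.

Step 16
Reactants: 22 (5R,7R,10R,11S,13S)-7-acetoxy-11-(tert-butyldimethylsilyloxy)-8,9-secokaura-8(14),16-diene-9,15-dione
Product: 23 (5R,7R,10R,11S,13S)-7-acetoxy-11-hydroxy-8,9-secokaura-8(14),16-diene-9,15-dione (target)
Conditions: HF·pyridine, THF, 0 °C → rt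
Reagents that add atoms: none
Why: Fluoride-driven desilylation in an acidic medium spares the base- and nucleophile-sensitive cross-conjugated dienone, the allylic acetate and the α-ketol.

**Compound list**
1 | 3,3-dimethyldihydrofuran-2(3H)-one | CC1(C)CCOC1=O | starting material
2 | ethyl 4-bromo-2,2-dimethylbutanoate | CCOC(=O)C(C)(C)CCBr | intermediate
3 | 4-bromo-2,2-dimethylbutanal | O=CC(C)(C)CCBr | intermediate
4 | (E)-6-bromo-4,4-dimethylhex-2-enal | O=C/C=C/C(C)(C)CCBr | intermediate
5 | methyl (S)-oxirane-2-carboxylate | COC(=O)[C@@H]1CO1 | starting material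
6 | methyl (R)-2-hydroxy-3-iodopropanoate | IC[C@H](O)C(=O)OC | intermediate
7 | methyl (R)-2-(tert-butyldimethylsilyloxy)-3-iodopropanoate | IC[C@H](O[Si](C)(C)C(C)(C)C)C(=O)OC | intermediate
8 | (R)-2-(tert-butyldimethylsilyloxy)-3-iodopropanal (not isolated) | IC[C@H](O[Si](C)(C)C(C)(C)C)C=O | intermediate
9 | (4R)-4-(tert-butyldimethylsilyloxy)-5-iodo-2-methylpent-1-en-3-ol, C3 epimers | IC[C@H](O[Si](C)(C)C(C)(C)C)C(O)C(C)=C | intermediate
10 | (R)-4-(tert-butyldimethylsilyloxy)cyclopent-2-en-1-one | O=C1C[C@@H](O[Si](C)(C)C(C)(C)C)C=C1 | starting material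
11 | trans-(3R,4R)-3-alkyl-4-silyloxycyclopentanone (Giese adduct) | C1C(=O)C[C@@H](O[Si](C)(C)C(C)(C)C)[C@@H]1C[C@H](O[Si](C)(C)C(C)(C)C)C(O)C(C)=C | intermediate
12 | (4R)-4-[(2S)-2-silyloxy-3-hydroxy-4-methylpent-4-enyl]cyclopent-2-enone | C1C(=O)C=C[C@@H]1C[C@H](O[Si](C)(C)C(C)(C)C)C(O)C(C)=C | intermediate
13 | 2-iodo derivative of 12 | C1C(=O)C(I)=C[C@@H]1C[C@H](O[Si](C)(C)C(C)(C)C)C(O)C(C)=C | intermediate
14 | iodoenone with α-silyloxy isopropenyl ketone arm | C1C(=O)C(I)=C[C@@H]1C[C@H](O[Si](C)(C)C(C)(C)C)C(=O)C(C)=C | intermediate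
15 | (7R)-allylic alcohol, ω-bromide | C1C(=O)C(=C[C@@H]1C[C@H](O[Si](C)(C)C(C)(C)C)C(=O)C(C)=C)[C@H](O)/C=C/C(C)(C)CCBr | intermediate
16 | (7R)-allylic alcohol, ω-iodide (cascade precursor) | C1C(=O)C(=C[C@@H]1C[C@H](O[Si](C)(C)C(C)(C)C)C(=O)C(C)=C)[C@H](O)/C=C/C(C)(C)CCI | intermediate
17 | 14-membered macrocyclic C10 α-keto radical (not isolated) | C1C(=O)C2=C[C@@H]1C[C@H](O[Si](C)(C)C(C)(C)C)C(=O)[C](C)CCCC(C)(C)/C=C/[C@H]2O | intermediate
18 | tricyclic 7-hydroxy-11-silyloxy-17-nor-dione | C1C(=O)C2=C[C@@H]1C[C@H](O[Si](C)(C)C(C)(C)C)C(=O)[C@]1(C)CCCC(C)(C)[C@H]1C[C@H]2O | intermediate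
19 | 7-acetate of 18 | C1C(=O)C2=C[C@@H]1C[C@H](O[Si](C)(C)C(C)(C)C)C(=O)[C@]1(C)CCCC(C)(C)[C@H]1C[C@H]2OC(C)=O | intermediate
20 | C16 dimethylaminomethyl ketone, C16 epimers (not isolated) | CN(C)CC1C(=O)C2=C[C@@H]1C[C@H](O[Si](C)(C)C(C)(C)C)C(=O)[C@]1(C)CCCC(C)(C)[C@H]1C[C@H]2OC(C)=O | intermediate
21 | C16 trimethylammoniomethyl ketone iodide (not isolated) | C[N+](C)(C)CC1C(=O)C2=C[C@@H]1C[C@H](O[Si](C)(C)C(C)(C)C)C(=O)[C@]1(C)CCCC(C)(C)[C@H]1C[C@H]2OC(C)=O.[I-] | intermediate
22 | 11-O-TBS ether of the target | C=C1C(=O)C2=C[C@@H]1C[C@H](O[Si](C)(C)C(C)(C)C)C(=O)[C@]1(C)CCCC(C)(C)[C@H]1C[C@H]2OC(C)=O | intermediate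
23 | (5R,7R,10R,11S,13S)-7-acetoxy-11-hydroxy-8,9-secokaura-8(14),16-diene-9,15-dione | C=C1C(=O)C2=C[C@@H]1C[C@H](O)C(=O)[C@]1(C)CCCC(C)(C)[C@H]1C[C@H]2OC(C)=O | target

**Step count**
- Total steps: 16.
- Longest linear sequence: 13 steps (5 → 23, steps 4–16).

**Steps most likely to fail**

1. Step 13. What may go wrong: premature hydrogen transfer to the primary radical or to the macrocyclic α-keto radical, oligomerisation, or poor facial selectivity in the transannular closure.
   - Fallback: both C–C bonds are made before any medium ring exists, and the ten-membered ring is closed last at C7–C8. It sets out from 12 and 4 and comes back at 18.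
   - Dess–Martin oxidation of 12 gives the deiodo bis-enone F1. Finkelstein exchange on 4 gives (E)-6-iodo-4,4-dimethylhex-2-enal F2.
   - With (Me3Si)3SiH/AIBN and F1 in excess, the radical from F2 adds to the isopropenyl ketone of F1 (Giese reaction). In the same chain the C10 radical closes 6-exo onto the now activated enal and gives the cyclohexyl acetaldehyde F3.
   - α-Iodination (I2, pyridine) gives the iodoenone aldehyde F4. An intramolecular Nozaki–Hiyama–Kishi coupling at high dilution then closes the ten-membered ring to 18, with C7 set by the ring conformation.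

2. Step 11. What may go wrong: insufficient reagent control at C7, or reductive loss of iodine from the iodoenone.
   - Fallback: stereocontrol is moved from the coupling to separation and invertive recycling. It sets out from 14 and 4 and comes back at 15.
   - The ligand-free Ni/Cr coupling gives 15 together with its (7S)-epimer F5, and these diastereomers are separated.
   - F5 is inverted by Mitsunobu reaction with formic acid (PPh3, DIAD) to the (7R)-formate F6. Brief methanolysis (KHCO3, MeOH, 0 °C) then gives 15.

3. Step 15. What may go wrong: competing deprotonation at C13 or at the acetate, followed by loss of acetate or scrambling of C13.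
   - Fallback: a Lewis-acid route without strong base. It sets out from 19 and comes back at 22.
   - Soft enolisation (TMSOTf, Et3N, CH2Cl2, −78 °C) gives the 15-trimethylsilyloxy cyclopentadiene F7.
   - Mukaiyama aldol hydroxymethylation with aqueous formaldehyde and Yb(OTf)3 gives the C16 hydroxymethyl ketone F8.
   - Mesylation and elimination (MsCl, Et3N, 0 °C) give 22.

**Further compounds**
F1 | step 13 | (4R)-4-[(2S)-2-(tert-butyldimethylsilyloxy)-4-methyl-3-oxopent-4-en-1-yl]cyclopent-2-en-1-one | C1C(=O)C=C[C@@H]1C[C@H](O[Si](C)(C)C(C)(C)C)C(=O)C(C)=C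
F2 | step 13 | (E)-6-iodo-4,4-dimethylhex-2-enal | O=C/C=C/C(C)(C)CCI
F3 | step 13 | cyclohexyl acetaldehyde with (5R,10R) ring and intact cyclopentenone | C1C(=O)C=C[C@@H]1C[C@H](O[Si](C)(C)C(C)(C)C)C(=O)[C@]1(C)CCCC(C)(C)[C@H]1CC=O
F4 | step 13 | 2-iodoenone derivative of F3 | C1C(=O)C(I)=C[C@@H]1C[C@H](O[Si](C)(C)C(C)(C)C)C(=O)[C@]1(C)CCCC(C)(C)[C@H]1CC=O
F5 | step 11 | (7S)-epimer of 15 | C1C(=O)C(=C[C@@H]1C[C@H](O[Si](C)(C)C(C)(C)C)C(=O)C(C)=C)[C@@H](O)/C=C/C(C)(C)CCBr
F6 | step 11 | (7R)-formate of 15 | C1C(=O)C(=C[C@@H]1C[C@H](O[Si](C)(C)C(C)(C)C)C(=O)C(C)=C)[C@H](OC=O)/C=C/C(C)(C)CCBr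
F7 | step 15 | 15-trimethylsilyloxy cyclopentadiene from 19 | C1=C(O[Si](C)(C)C)C2=C[C@@H]1C[C@H](O[Si](C)(C)C(C)(C)C)C(=O)[C@]1(C)CCCC(C)(C)[C@H]1C[C@H]2OC(C)=O
F8 | step 15 | C16 hydroxymethyl ketone, C16 epimers | OCC1C(=O)C2=C[C@@H]1C[C@H](O[Si](C)(C)C(C)(C)C)C(=O)[C@]1(C)CCCC(C)(C)[C@H]1C[C@H]2OC(C)=O
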